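**Retrosynthetic overview**
- Hypoxyterpoid A ⇒ its 8-oxo-17-nor analogue: the exocyclic C8=C17 alkene is put back last by Wittig methylenation.
- 2α-Hydroxy 8-ketone ⇒ 8-oxo-17-nor diacid: the C2–O bond is made by a site- and face-selective C–H aminoxylation (decatungstate hydrogen abstraction, nitroxide capture, N–O cleavage). This is the key step and sets C2.
- 8-Oxo-17-nor diacid ⇒ (+)-agathic acid by chemoselective ozonolysis of the exocyclic alkene. The ketone masks the alkene and deactivates the ring B C–H bonds.
- No ring is formed: rings A and B (trans-decalin) and the stereocentres C4, C5, C9 and C10 come intact from agathic acid, and both acids stay unprotected throughout.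

Assumption: (+)-agathic acid (1, CAS 640-28-8), the main diacid of commercial Manila copal resin and a catalogue compound, is taken as the commercially available starting material.

**Step 1**
Reactants: 1 (+)-agathic acid
Product: 3 keto diacid 8-oxo-17-norlabd-13E-ene-15,19-dioic acid, via spiro-ozonide 2 (not isolated)
Conditions: O3, CH2Cl2, −78 °C (Sudan Red 7B end point); then PPh3, −78 °C → rt
Reagents that add atoms: ozone, O=[O+][O-]
Why: Criegee ozonolysis, in which electrophilic O3 adds to the electron-rich 1,1-disubstituted C8(17) alkene much faster than to the conjugated, electron-poor C13 enoic acid (the dye end point stops the feed), PPh3 reduces the ozonide to the ketone, and no stereocentre is touched (C9 keeps its equatorial side chain).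

**Step 2**
Reactants: 3 8-oxo-17-norlabd-13E-ene-15,19-dioic acid
Product: 5 2α-hydroxy-8-oxo-17-norlabd-13E-ene-15,19-dioic acid, via C2 alkoxyamine 4 (not isolated)
Conditions: (nBu4N)4[W10O32] (5 mol %), TEMPO (2.5 equiv, syringe pump), MeCN, 390 nm, 25 °C, Ar; then Zn, AcOH/THF/H2O, 50 °C
Reagents that add atoms: TEMPO (2,2,6,6-tetramethylpiperidin-1-oxyl), CC1(C)CCCC(C)(C)N1[O]
Why: Proposed new method: photoexcited (nBu4N)4[W10O32] should abstract the exposed equatorial 2α-H, the most hydridic and least hindered C–H left (the C8 ketone deactivates ring B, the C19 acid deactivates C3 and C5, and the γ-C–H bonds of the enoic acid are polarity-mismatched vinylogous α-positions); the planar C2 radical is then captured by TEMPO from the α face only, because the β face is closed by the syn-axial C20 methyl and C19 carboxyl, which sets the 2α (2R) C–O bond; a second TEMPO takes the hydrogen from the reduced polyoxotungstate, the remaining C2–H is the shielded axial one so over-oxidation is held back, and Zn/AcOH cleaves N–O without touching C2; the closest known chemistry is decatungstate C2–H fluorination, alkylation and arylation of sclareolide and nitroxide capture of alkyl radicals, whereas a preparative decatungstate C–H aminoxylation of an unactivated ring methylene in a free keto diacid has not been shown.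

**Step 3**
Reactants: 5 2α-hydroxy-8-oxo-17-norlabd-13E-ene-15,19-dioic acid
Product: 6 hypoxyterpoid A
Conditions: Ph3PCH3Br (6 equiv), KOtBu (6 equiv), THF, 0 → 50 °C; then aq. HCl to pH 3
Reagents that add atoms: methyltriphenylphosphonium bromide, C[P+](c1ccccc1)(c1ccccc1)c1ccccc1.[Br-]
Why: Wittig methylenation of the hindered C8 ketone with excess ylide, in which the two carboxylates and the alkoxide formed in the flask keep the enoate from conjugate addition, C9 stays in its stable equatorial configuration, and the C13 E-alkene and C2 are untouched.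

**Compound list**
1 | (+)-agathic acid, labda-8(17),13E-diene-15,19-dioic acid (5α-H, 9α-H, 10β-methyl, 4β-carboxyl) | C=C1CC[C@@H]2[C@](C)(CCC[C@]2(C)C(=O)O)[C@H]1CC/C(C)=C/C(=O)O | starting material
2 | spiro-ozonide of 1 (1,2,4-trioxolane spanning C8 and C17, mixture at C8) | O1COOC12CC[C@@H]3[C@](C)(CCC[C@]3(C)C(=O)O)[C@H]2CC/C(C)=C/C(=O)O | intermediate
3 | 8-oxo-17-norlabd-13E-ene-15,19-dioic acid | O=C1CC[C@@H]2[C@](C)(CCC[C@]2(C)C(=O)O)[C@H]1CC/C(C)=C/C(=O)O | intermediate
4 | 2α-(2,2,6,6-tetramethylpiperidin-1-yloxy)-8-oxo-17-norlabd-13E-ene-15,19-dioic acid | O=C1CC[C@@H]2[C@](C)(C[C@@H](ON3C(C)(C)CCCC3(C)C)C[C@]2(C)C(=O)O)[C@H]1CC/C(C)=C/C(=O)O | intermediate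
5 | 2α-hydroxy-8-oxo-17-norlabd-13E-ene-15,19-dioic acid | O=C1CC[C@@H]2[C@](C)(C[C@@H](O)C[C@]2(C)C(=O)O)[C@H]1CC/C(C)=C/C(=O)O | intermediate
6 | hypoxyterpoid A, (2R)-2α-hydroxylabda-8(17),13E-diene-15,19-dioic acid | C=C1CC[C@@H]2[C@](C)(C[C@@H](O)C[C@]2(C)C(=O)O)[C@H]1CC/C(C)=C/C(=O)O | target

**Totals**
Total step count: 3. Longest linear sequence: 3.

**Steps most likely to fail**

Step 2 (the new C–H aminoxylation). The risks are quenching of the excited polyoxotungstate by TEMPO and competing hydrogen abstraction in the side chain (C11, C12, C16). The fallback drops nitroxide capture for aerobic oxygen capture, which is known decatungstate photo-oxygenation. It sets out from 3: (nBu4N)4[W10O32] (2 mol %), O2 (1 atm), MeCN/H2O, 390 nm, stopped at partial conversion, gives by α-face capture of O2 the 2α-hydroperoxy-8-oxo-17-norlabd-13E-ene-15,19-dioic acid F1. PPh3 in THF at 0 °C reduces this to 5, where the route is rejoined.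

Step 1 (chemoselective ozonolysis). The risk is partial cleavage of the C13 enoic acid. The fallback replaces ozone by a peracid, which does not attack enoic acids. It sets out from 1: mCPBA, CH2Cl2, 0 °C gives the 8,17-epoxylabd-13E-ene-15,19-dioic acid F2 (configuration at C8 irrelevant). H5IO6 in THF/H2O then opens and cleaves the epoxide to 3, where the route is rejoined.

Step 3 (Wittig on a hindered, enolisable ketone in a trianion). The risks are enolisation instead of addition and poor solubility of the salts. The fallback is a Peterson olefination with a non-basic organocerium. It sets out from 5: Me3SiCH2MgCl/CeCl3 (excess), THF, −78 → 0 °C gives the 2α,8-dihydroxy-17-(trimethylsilyl)labd-13E-ene-15,19-dioic acid F3. KH in THF at 25 °C then eliminates silanolate regiospecifically towards C17 and gives 6 after acidic work-up.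

**Further compounds**
F1 | step 2 | 2α-hydroperoxy-8-oxo-17-norlabd-13E-ene-15,19-dioic acid | O=C1CC[C@@H]2[C@](C)(C[C@@H](OO)C[C@]2(C)C(=O)O)[C@H]1CC/C(C)=C/C(=O)O
F2 | step 1 | 8,17-epoxylabd-13E-ene-15,19-dioic acid (mixture at C8) | C1OC12CC[C@@H]3[C@](C)(CCC[C@]3(C)C(=O)O)[C@H]2CC/C(C)=C/C(=O)O
F3 | step 3 | 2α,8-dihydroxy-17-(trimethylsilyl)labd-13E-ene-15,19-dioic acid (mixture at C8) | C[Si](C)(C)CC1(O)CC[C@@H]2[C@](C)(C[C@@H](O)C[C@]2(C)C(=O)O)[C@H]1CC/C(C)=C/C(=O)O
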